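## Retrosynthetic overview

1. The target is reached from a 2,8-trans 2-allyl-oxocane by C7 chlorination (inversion), C10 acetylation, conversion of the allyl group into the (E)-enyne (cross-metathesis, Colvin homologation) and a final C13 bromination (inversion).
2. The only ring (oxocane, C6–O–C12) is formed once: Shiina lactonisation of a seco acid to an eight-membered lactone, then reductive acetylation and C-allylation of the oxocarbenium ion, which sets C6.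
3. The seco acid comes from an open chain in which a furan is the masked C6 carboxyl, C9–Cl is installed by SN2 before any transannular ether oxygen exists, and C7 is set by Evans–Tishchenko reduction.
4. Key C8–C9 bond: Felkin–Anh-controlled Mukaiyama aldol between the enol silane of 2-acetylfuran (C6–C8) and an α-silyloxy aldehyde (C9–C15).
5. That aldehyde comes from (S)-α-hydroxy-γ-butyrolactone (C9–C12, C10 stereocentre) and a Brown (Z)-γ-alkoxyallylboration (C12 and C13 stereocentres, C13–C15).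

Assumption: (S)-α-hydroxy-γ-butyrolactone, 2-acetylfuran and all reagents are bought; positions are given in acetogenin numbering C1–C15 (ring oxygen on C6 and C12).

Abbreviations in names: TBS = tert-butyldimethylsilyl, TBDPS = tert-butyldiphenylsilyl, TES = triethylsilyl, MOM = methoxymethyl, Ipc = isopinocampheyl, MNBA = 2-methyl-6-nitrobenzoic anhydride.

## Route

Step 1
Reactants: 1 (S)-3-hydroxydihydrofuran-2(3H)-one
Product: 2 (S)-3-(TBDPSO)dihydrofuran-2(3H)-one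
Conditions: TBDPSCl, imidazole, DMF, 0 °C → rt
Reagents that add atoms: tert-butyl(chloro)diphenylsilane, CC(C)(C)[Si](Cl)(c1ccccc1)c1ccccc1
Why: Imidazole-promoted silylation of the secondary alcohol gives a bulky, non-chelating ether that later enforces Felkin–Anh control at C9 and outlasts the TES and TBS ethers.

Step 2
Reactants: 2 (S)-3-(TBDPSO)dihydrofuran-2(3H)-one
Product: 3 (S)-2-(TBDPSO)-4-hydroxy-N-methoxy-N-methylbutanamide
Conditions: MeNH(OMe)·HCl, AlMe3, CH2Cl2, 0 °C → rt; aq. potassium sodium tartrate; used at once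
Reagents that add atoms: N,O-dimethylhydroxylamine hydrochloride, CNOC.Cl
Why: Weinreb aminolysis of the lactone with the aluminium amide opens the ring without touching C10 and gives an amide that can later be stopped at the aldehyde.

Step 3
Reactants: 3 (S)-2-(TBDPSO)-4-hydroxy-N-methoxy-N-methylbutanamide
Product: 4 (S)-2-(TBDPSO)-N-methoxy-N-methyl-4-oxobutanamide
Conditions: TEMPO (10 mol%), PhI(OAc)2, CH2Cl2, rt
Reagents that add atoms: none
Why: Oxoammonium (TEMPO) oxidation takes the primary alcohol to the aldehyde under near-neutral conditions, so the β-silyloxy aldehyde neither eliminates nor epimerises.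

Step 4
Reactants: 4 (S)-2-(TBDPSO)-N-methoxy-N-methyl-4-oxobutanamide
Product: 5 (2S,4R,5R)-2-(TBDPSO)-4-hydroxy-N-methoxy-5-(methoxymethoxy)-N-methylhept-6-enamide
Conditions: CH2=CHCH2OCH2OCH3, s-BuLi, THF, −78 °C; (−)-Ipc2BOMe [from (+)-α-pinene]; BF3·OEt2; then 4, −78 °C; HOCH2CH2NH2 work-up
Reagents that add atoms: allyl methoxymethyl ether, C=CCOCOC
Why: Brown (Z)-γ-alkoxyallylboration (carbonyl allylation) passes through a closed chair transition state that gives the syn C12-OH/C13-OMOM pair, and the Ipc groups from (+)-α-pinene direct attack to the Si face to set 12R,13R under reagent control.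

Step 5
Reactants: 5 (2S,4R,5R)-2-(TBDPSO)-4-hydroxy-N-methoxy-5-(methoxymethoxy)-N-methylhept-6-enamide
Product: 6 (2S,4R,5R)-2-(TBDPSO)-N-methoxy-5-(methoxymethoxy)-N-methyl-4-(TESO)hept-6-enamide
Conditions: Et3SiOTf, 2,6-lutidine, CH2Cl2, −78 °C
Reagents that add atoms: triethylsilyl trifluoromethanesulfonate, CC[Si](CC)(CC)OS(=O)(=O)C(F)(F)F
Why: Silylation under non-basic conditions caps the C12 hydroxyl before it can lactonise onto the Weinreb amide, with the most labile of the three silyl groups.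

Step 6
Reactants: 6 (2S,4R,5R)-2-(TBDPSO)-N-methoxy-5-(methoxymethoxy)-N-methyl-4-(TESO)hept-6-enamide
Product: 7 (2S,4R,5R)-2-(TBDPSO)-N-methoxy-5-(methoxymethoxy)-N-methyl-4-(TESO)heptanamide
Conditions: H2 (1 atm), RhCl(PPh3)3 (5 mol%), toluene, rt
Reagents that add atoms: none
Why: Homogeneous hydrogenation reduces the terminal vinyl group to the C14–C15 ethyl group without hydrogenolysis of the allylic C–O bond or the N–O bond.

Step 7
Reactants: 7 (2S,4R,5R)-2-(TBDPSO)-N-methoxy-5-(methoxymethoxy)-N-methyl-4-(TESO)heptanamide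
Product: 8 (2S,4R,5R)-2-(TBDPSO)-5-(methoxymethoxy)-4-(TESO)heptanal
Conditions: iBu2AlH, THF, −78 °C; aq. potassium sodium tartrate
Reagents that add atoms: none
Why: Weinreb amide reduction stops at the chelated tetrahedral intermediate and releases the α-silyloxy aldehyde only on work-up, without epimerisation at C10.

Step 8
Reactants: 9 2-acetylfuran
Product: 10 {[1-(furan-2-yl)ethenyl]oxy}trimethylsilane
Conditions: Me3SiOTf, Et3N, CH2Cl2, 0 °C
Reagents that add atoms: trimethylsilyl trifluoromethanesulfonate, C[Si](C)(C)OS(=O)(=O)C(F)(F)F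
Why: Soft enolisation of a ketone with a single enolisable position gives one enol silane, and the furan carries C6 as a masked carboxyl.

Step 9
Reactants: 8 (2S,4R,5R)-2-(TBDPSO)-5-(methoxymethoxy)-4-(TESO)heptanal; 10 {[1-(furan-2-yl)ethenyl]oxy}trimethylsilane
Product: 11 (3R,4S,6R,7R)-4-(TBDPSO)-1-(furan-2-yl)-3-hydroxy-7-(methoxymethoxy)-6-(TESO)nonan-1-one
Conditions: BF3·OEt2, CH2Cl2, −78 °C; sat. aq. NaHCO3
Reagents that add atoms: none
Why: Intermolecular Mukaiyama aldol joins C6–C8 to C9–C15, and with monodentate BF3 the open transition state follows the polar Felkin–Anh model so the nucleophile adds anti to the α-silyloxy group and sets 9R (anti to C10–O).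

Step 10
Reactants: 11 (3R,4S,6R,7R)-4-(TBDPSO)-1-(furan-2-yl)-3-hydroxy-7-(methoxymethoxy)-6-(TESO)nonan-1-one
Product: 12 (1R,3R,4S,6R,7R)-4-(TBDPSO)-1-(furan-2-yl)-1-hydroxy-7-(methoxymethoxy)-6-(TESO)nonan-3-yl acetate
Conditions: SmI2 (30 mol%), CH3CHO (8 equiv), THF, −10 °C
Reagents that add atoms: acetaldehyde, CC=O
Why: Evans–Tishchenko reduction delivers hydride intramolecularly from the samarium-bound hemiacetal through a chair transition state, giving the 1,3-anti alcohol (7R) and leaving the acetate on C9–O so that only C7–OH is free.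

Step 11
Reactants: 12 (1R,3R,4S,6R,7R)-4-(TBDPSO)-1-(furan-2-yl)-1-hydroxy-7-(methoxymethoxy)-6-(TESO)nonan-3-yl acetate
Product: 13 (1R,3R,4S,6R,7R)-1-(TBSO)-4-(TBDPSO)-1-(furan-2-yl)-7-(methoxymethoxy)-6-(TESO)nonan-3-yl acetate
Conditions: t-BuMe2SiOTf, 2,6-lutidine, CH2Cl2, −78 °C
Reagents that add atoms: tert-butyldimethylsilyl trifluoromethanesulfonate, CC(C)(C)[Si](C)(C)OS(=O)(=O)C(F)(F)F
Why: Prompt silylation of the C7 alcohol fixes the differentiation before 1,3-acyl migration can occur and places a group of intermediate lability on C7.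

Step 12
Reactants: 13 (1R,3R,4S,6R,7R)-1-(TBSO)-4-(TBDPSO)-1-(furan-2-yl)-7-(methoxymethoxy)-6-(TESO)nonan-3-yl acetate
Product: 14 (1R,3R,4S,6R,7R)-1-(TBSO)-4-(TBDPSO)-1-(furan-2-yl)-7-(methoxymethoxy)-6-(TESO)nonan-3-ol
Conditions: K2CO3 (0.3 equiv), MeOH, 0 °C → rt
Reagents that add atoms: none
Why: Mild methanolysis removes the acetate to free only the C9 hydroxyl while the three silyl ethers and the MOM ether stay in place.

Step 13
Reactants: 14 (1R,3R,4S,6R,7R)-1-(TBSO)-4-(TBDPSO)-1-(furan-2-yl)-7-(methoxymethoxy)-6-(TESO)nonan-3-ol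
Product: 16 2-{(1R,3S,4S,6R,7R)-1-(TBSO)-4-(TBDPSO)-3-chloro-7-(methoxymethoxy)-6-(TESO)nonyl}furan, via C9 triflate 15 (not isolated)
Conditions: Tf2O, pyridine, CH2Cl2, −40 °C; then Bu4NCl (5 equiv), −40 → 0 °C
Reagents that add atoms: tetrabutylammonium chloride, [Cl-].CCCC[N+](CCCC)(CCCC)CCCC
Why: SN2 displacement of the secondary triflate by excess soluble chloride at low temperature inverts C9 (9R → 9S) on the open chain, where no ring oxygen can participate transannularly.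

Step 14
Reactants: 16 2-{(1R,3S,4S,6R,7R)-1-(TBSO)-4-(TBDPSO)-3-chloro-7-(methoxymethoxy)-6-(TESO)nonyl}furan
Product: 17 (2R,4S,5S,7R,8R)-2-(TBSO)-5-(TBDPSO)-4-chloro-8-(methoxymethoxy)-7-(TESO)decanoic acid
Conditions: O3, CH2Cl2/MeOH (3:1), −78 °C; then Me2S, −78 °C → rt; H2O
Reagents that add atoms: ozone, [O-][O+]=O
Why: Ozonolysis cleaves both furan double bonds and unmasks the C6 carboxylic acid without touching silyl ethers, the chloride or the C7 stereocentre.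

Step 15
Reactants: 17 (2R,4S,5S,7R,8R)-2-(TBSO)-5-(TBDPSO)-4-chloro-8-(methoxymethoxy)-7-(TESO)decanoic acid
Product: 18 (2R,4S,5S,7R,8R)-2-(TBSO)-5-(TBDPSO)-4-chloro-7-hydroxy-8-(methoxymethoxy)decanoic acid
Conditions: PPTS, MeOH/CH2Cl2, 0 °C → rt
Reagents that add atoms: none
Why: Mild acid solvolysis removes only the TES ether, the most labile of the three silyl groups, and frees the C12 hydroxyl.

Step 16
Reactants: 18 (2R,4S,5S,7R,8R)-2-(TBSO)-5-(TBDPSO)-4-chloro-7-hydroxy-8-(methoxymethoxy)decanoic acid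
Product: 19 (3R,5S,6S,8R)-3-(TBSO)-6-(TBDPSO)-5-chloro-8-[(1R)-1-(methoxymethoxy)propyl]oxocan-2-one
Conditions: MNBA (1.5 equiv), DMAP (6 equiv), CH2Cl2 (2 mM, slow addition of 18 over 12 h), rt
Reagents that add atoms: none
Why: Shiina macrolactonisation at high dilution closes the eight-membered ring through the mixed anhydride, as it does for the similarly substituted saturated seco acids of octalactin-type lactones, and touches no stereocentre.

Step 17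
Reactants: 19 (3R,5S,6S,8R)-3-(TBSO)-6-(TBDPSO)-5-chloro-8-[(1R)-1-(methoxymethoxy)propyl]oxocan-2-one
Product: 21 (3R,5S,6S,8R)-3-(TBSO)-6-(TBDPSO)-5-chloro-8-[(1R)-1-(methoxymethoxy)propyl]oxocan-2-yl acetate (both C2 epimers), via aluminium lactolate 20 (not isolated)
Conditions: iBu2AlH, CH2Cl2, −78 °C; then pyridine, DMAP, Ac2O, −78 → 0 °C
Reagents that add atoms: acetic anhydride, CC(=O)OC(C)=O
Why: Rychnovsky reductive acetylation traps the low-temperature aluminium lactolate as the α-acetoxy ether before it can open to a hydroxy aldehyde.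

Step 18
Reactants: 21 (3R,5S,6S,8R)-3-(TBSO)-6-(TBDPSO)-5-chloro-8-[(1R)-1-(methoxymethoxy)propyl]oxocan-2-yl acetate
Product: 23 (2R,4S,5S,7R,8S)-8-allyl-7-(TBSO)-4-(TBDPSO)-5-chloro-2-[(1R)-1-(methoxymethoxy)propyl]oxocane, via oxocarbenium ion 22 (not isolated)
Conditions: CH2=CHCH2SiMe3 (4 equiv), BF3·OEt2, CH2Cl2, −78 °C
Reagents that add atoms: allyltrimethylsilane, C=CC[Si](C)(C)C
Why: Hosomi–Sakurai allylation of the cyclic oxocarbenium ion is expected to occur on the face opposite both the C12 side chain and the adjacent C7 silyloxy group, setting 6S (2,8-trans, allyl trans to C7–O).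

Step 19
Reactants: 23 (2R,4S,5S,7R,8S)-8-allyl-7-(TBSO)-4-(TBDPSO)-5-chloro-2-[(1R)-1-(methoxymethoxy)propyl]oxocane
Product: 24 (2R,4S,5S,7R,8S)-8-allyl-4-(TBDPSO)-5-chloro-2-[(1R)-1-(methoxymethoxy)propyl]oxocan-7-ol
Conditions: HF·pyridine, pyridine, THF, 0 °C → rt
Reagents that add atoms: none
Why: Buffered acidic fluoride cleaves the TBS ether much faster than the TBDPS ether and leaves the MOM ether alone.

Step 20
Reactants: 24 (2R,4S,5S,7R,8S)-8-allyl-4-(TBDPSO)-5-chloro-2-[(1R)-1-(methoxymethoxy)propyl]oxocan-7-ol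
Product: 25 (2R,4S,5S,7S,8S)-8-allyl-4-(TBDPSO)-5,7-dichloro-2-[(1R)-1-(methoxymethoxy)propyl]oxocane
Conditions: (n-C8H17)3P, CCl4, toluene, 70 °C
Reagents that add atoms: carbon tetrachloride, ClC(Cl)(Cl)Cl
Why: Appel-type chlorination through the alkoxyphosphonium salt displaces with inversion (7R → 7S), the tactic used for C7 chlorides of halogenated Laurencia oxocenes.

Step 21
Reactants: 25 (2R,4S,5S,7S,8S)-8-allyl-4-(TBDPSO)-5,7-dichloro-2-[(1R)-1-(methoxymethoxy)propyl]oxocane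
Product: 26 (2R,4S,5S,7S,8S)-8-allyl-5,7-dichloro-2-[(1R)-1-(methoxymethoxy)propyl]oxocan-4-ol
Conditions: Bu4NF, AcOH (1:1), THF, rt → 40 °C
Reagents that add atoms: none
Why: Acetic-acid-buffered fluoride removes the last silyl ether without building up a free alkoxide next to the C9 chloride, so no epoxide forms.

Step 22
Reactants: 26 (2R,4S,5S,7S,8S)-8-allyl-5,7-dichloro-2-[(1R)-1-(methoxymethoxy)propyl]oxocan-4-ol
Product: 27 (2R,4S,5S,7S,8S)-8-allyl-5,7-dichloro-2-[(1R)-1-(methoxymethoxy)propyl]oxocan-4-yl acetate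
Conditions: Ac2O, pyridine, DMAP (cat.), CH2Cl2, rt
Reagents that add atoms: acetic anhydride, CC(=O)OC(C)=O
Why: Standard DMAP-catalysed acylation installs the C10 acetate with retention.

Step 23
Reactants: 27 (2R,4S,5S,7S,8S)-8-allyl-5,7-dichloro-2-[(1R)-1-(methoxymethoxy)propyl]oxocan-4-yl acetate
Product: 28 (2R,4S,5S,7S,8S)-5,7-dichloro-2-[(1R)-1-(methoxymethoxy)propyl]-8-[(2E)-4-oxobut-2-en-1-yl]oxocan-4-yl acetate
Conditions: (E)-crotonaldehyde (10 equiv), second-generation Grubbs catalyst RuCl2(H2IMes)(PCy3)(=CHPh) (5 mol%), CH2Cl2, 40 °C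
Reagents that add atoms: (E)-crotonaldehyde, C/C=C/C=O
Why: Cross-metathesis of the terminal alkene with an excess of the electron-poor enal is selective for the (E)-enal and fixes the C3=C4 geometry.

Step 24
Reactants: 28 (2R,4S,5S,7S,8S)-5,7-dichloro-2-[(1R)-1-(methoxymethoxy)propyl]-8-[(2E)-4-oxobut-2-en-1-yl]oxocan-4-yl acetate
Product: 29 (2R,4S,5S,7S,8S)-5,7-dichloro-2-[(1R)-1-(methoxymethoxy)propyl]-8-[(2E)-pent-2-en-4-yn-1-yl]oxocan-4-yl acetate
Conditions: Me3SiCHN2, n-BuLi, THF, −78 °C; then 28, −78 → 0 °C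
Reagents that add atoms: trimethylsilyldiazomethane, C[Si](C)(C)C=[N+]=[N-]
Why: Colvin homologation (addition, Peterson elimination, 1,2-hydride shift of the alkylidene carbene) turns the aldehyde into the terminal alkyne at low temperature, which spares the acetate and the secondary chlorides and keeps the (E)-alkene.

Step 25
Reactants: 29 (2R,4S,5S,7S,8S)-5,7-dichloro-2-[(1R)-1-(methoxymethoxy)propyl]-8-[(2E)-pent-2-en-4-yn-1-yl]oxocan-4-yl acetate
Product: 30 (2R,4S,5S,7S,8S)-5,7-dichloro-2-[(1R)-1-hydroxypropyl]-8-[(2E)-pent-2-en-4-yn-1-yl]oxocan-4-yl acetate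
Conditions: ZnBr2, n-PrSH, CH2Cl2, 0 °C, 10 min
Reagents that add atoms: none
Why: Lewis-acid/thiol cleavage removes the MOM acetal within minutes and leaves the acetate, the chlorides and the enyne untouched.

Step 26
Reactants: 30 (2R,4S,5S,7S,8S)-5,7-dichloro-2-[(1R)-1-hydroxypropyl]-8-[(2E)-pent-2-en-4-yn-1-yl]oxocan-4-yl acetate
Product: 31 (2R,4S,5S,7S,8S)-2-[(1S)-1-bromopropyl]-5,7-dichloro-8-[(2E)-pent-2-en-4-yn-1-yl]oxocan-4-yl acetate
Conditions: CBr4, (n-C8H17)3P, toluene, 70 °C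
Reagents that add atoms: carbon tetrabromide, BrC(Br)(Br)Br
Why: Appel-type bromination of the C13 alcohol proceeds with inversion (13R → 13S), the established last step of laurencin-type syntheses.

## Compound list

1 | (S)-3-hydroxydihydrofuran-2(3H)-one | O=C1OCC[C@@H]1O | starting material
2 | (S)-3-(TBDPSO)dihydrofuran-2(3H)-one | O=C1OCC[C@@H]1O[Si](c2ccccc2)(c2ccccc2)C(C)(C)C | intermediate
3 | (S)-2-(TBDPSO)-4-hydroxy-N-methoxy-N-methylbutanamide | CON(C)C(=O)[C@@H](O[Si](c1ccccc1)(c1ccccc1)C(C)(C)C)CCO | intermediate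
4 | (S)-2-(TBDPSO)-N-methoxy-N-methyl-4-oxobutanamide | CON(C)C(=O)[C@@H](O[Si](c1ccccc1)(c1ccccc1)C(C)(C)C)CC=O | intermediate
5 | (2S,4R,5R)-2-(TBDPSO)-4-hydroxy-N-methoxy-5-(methoxymethoxy)-N-methylhept-6-enamide | CON(C)C(=O)[C@@H](O[Si](c1ccccc1)(c1ccccc1)C(C)(C)C)C[C@@H](O)[C@H](OCOC)C=C | intermediate
6 | (2S,4R,5R)-2-(TBDPSO)-N-methoxy-5-(methoxymethoxy)-N-methyl-4-(TESO)hept-6-enamide | CON(C)C(=O)[C@@H](O[Si](c1ccccc1)(c1ccccc1)C(C)(C)C)C[C@@H](O[Si](CC)(CC)CC)[C@H](OCOC)C=C | intermediate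
7 | (2S,4R,5R)-2-(TBDPSO)-N-methoxy-5-(methoxymethoxy)-N-methyl-4-(TESO)heptanamide | CON(C)C(=O)[C@@H](O[Si](c1ccccc1)(c1ccccc1)C(C)(C)C)C[C@@H](O[Si](CC)(CC)CC)[C@H](OCOC)CC | intermediate
8 | (2S,4R,5R)-2-(TBDPSO)-5-(methoxymethoxy)-4-(TESO)heptanal | O=C[C@@H](O[Si](c1ccccc1)(c1ccccc1)C(C)(C)C)C[C@@H](O[Si](CC)(CC)CC)[C@H](OCOC)CC | intermediate
9 | 2-acetylfuran | CC(=O)c1ccco1 | starting material
10 | {[1-(furan-2-yl)ethenyl]oxy}trimethylsilane | C=C(O[Si](C)(C)C)c1ccco1 | intermediate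
11 | (3R,4S,6R,7R)-4-(TBDPSO)-1-(furan-2-yl)-3-hydroxy-7-(methoxymethoxy)-6-(TESO)nonan-1-one | O=C(c1ccco1)C[C@@H](O)[C@@H](O[Si](c1ccccc1)(c1ccccc1)C(C)(C)C)C[C@@H](O[Si](CC)(CC)CC)[C@H](OCOC)CC | intermediate
12 | (1R,3R,4S,6R,7R)-4-(TBDPSO)-1-(furan-2-yl)-1-hydroxy-7-(methoxymethoxy)-6-(TESO)nonan-3-yl acetate | O[C@@H](c1ccco1)C[C@@H](OC(C)=O)[C@@H](O[Si](c1ccccc1)(c1ccccc1)C(C)(C)C)C[C@@H](O[Si](CC)(CC)CC)[C@H](OCOC)CC | intermediate
13 | (1R,3R,4S,6R,7R)-1-(TBSO)-4-(TBDPSO)-1-(furan-2-yl)-7-(methoxymethoxy)-6-(TESO)nonan-3-yl acetate | CC(C)(C)[Si](C)(C)O[C@@H](c1ccco1)C[C@@H](OC(C)=O)[C@@H](O[Si](c1ccccc1)(c1ccccc1)C(C)(C)C)C[C@@H](O[Si](CC)(CC)CC)[C@H](OCOC)CC | intermediate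
14 | (1R,3R,4S,6R,7R)-1-(TBSO)-4-(TBDPSO)-1-(furan-2-yl)-7-(methoxymethoxy)-6-(TESO)nonan-3-ol | CC(C)(C)[Si](C)(C)O[C@@H](c1ccco1)C[C@@H](O)[C@@H](O[Si](c1ccccc1)(c1ccccc1)C(C)(C)C)C[C@@H](O[Si](CC)(CC)CC)[C@H](OCOC)CC | intermediate
15 | (1R,3R,4S,6R,7R)-1-(TBSO)-4-(TBDPSO)-1-(furan-2-yl)-7-(methoxymethoxy)-6-(TESO)nonan-3-yl trifluoromethanesulfonate | CC(C)(C)[Si](C)(C)O[C@@H](c1ccco1)C[C@@H](OS(=O)(=O)C(F)(F)F)[C@@H](O[Si](c1ccccc1)(c1ccccc1)C(C)(C)C)C[C@@H](O[Si](CC)(CC)CC)[C@H](OCOC)CC | intermediate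
16 | 2-{(1R,3S,4S,6R,7R)-1-(TBSO)-4-(TBDPSO)-3-chloro-7-(methoxymethoxy)-6-(TESO)nonyl}furan | CC(C)(C)[Si](C)(C)O[C@@H](c1ccco1)C[C@H](Cl)[C@@H](O[Si](c1ccccc1)(c1ccccc1)C(C)(C)C)C[C@@H](O[Si](CC)(CC)CC)[C@H](OCOC)CC | intermediate
17 | (2R,4S,5S,7R,8R)-2-(TBSO)-5-(TBDPSO)-4-chloro-8-(methoxymethoxy)-7-(TESO)decanoic acid | OC(=O)[C@H](O[Si](C)(C)C(C)(C)C)C[C@H](Cl)[C@@H](O[Si](c1ccccc1)(c1ccccc1)C(C)(C)C)C[C@@H](O[Si](CC)(CC)CC)[C@H](OCOC)CC | intermediate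
18 | (2R,4S,5S,7R,8R)-2-(TBSO)-5-(TBDPSO)-4-chloro-7-hydroxy-8-(methoxymethoxy)decanoic acid | OC(=O)[C@H](O[Si](C)(C)C(C)(C)C)C[C@H](Cl)[C@@H](O[Si](c1ccccc1)(c1ccccc1)C(C)(C)C)C[C@@H](O)[C@H](OCOC)CC | intermediate
19 | (3R,5S,6S,8R)-3-(TBSO)-6-(TBDPSO)-5-chloro-8-[(1R)-1-(methoxymethoxy)propyl]oxocan-2-one | O=C1O[C@@H]([C@H](OCOC)CC)C[C@H](O[Si](c2ccccc2)(c2ccccc2)C(C)(C)C)[C@@H](Cl)C[C@H]1O[Si](C)(C)C(C)(C)C | intermediate
20 | diisobutylaluminium (3R,5S,6S,8R)-3-(TBSO)-6-(TBDPSO)-5-chloro-8-[(1R)-1-(methoxymethoxy)propyl]oxocan-2-olate | CC(C)C[Al](CC(C)C)OC1O[C@@H]([C@H](OCOC)CC)C[C@H](O[Si](c2ccccc2)(c2ccccc2)C(C)(C)C)[C@@H](Cl)C[C@H]1O[Si](C)(C)C(C)(C)C | intermediate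
21 | (3R,5S,6S,8R)-3-(TBSO)-6-(TBDPSO)-5-chloro-8-[(1R)-1-(methoxymethoxy)propyl]oxocan-2-yl acetate (both C2 epimers) | CC(=O)OC1O[C@@H]([C@H](OCOC)CC)C[C@H](O[Si](c2ccccc2)(c2ccccc2)C(C)(C)C)[C@@H](Cl)C[C@H]1O[Si](C)(C)C(C)(C)C | intermediate
22 | cyclic oxocarbenium ion (O1=C2) derived from 21, (3R,5S,6S,8R) | C1=[O+][C@@H]([C@H](OCOC)CC)C[C@H](O[Si](c2ccccc2)(c2ccccc2)C(C)(C)C)[C@@H](Cl)C[C@H]1O[Si](C)(C)C(C)(C)C | intermediate
23 | (2R,4S,5S,7R,8S)-8-allyl-7-(TBSO)-4-(TBDPSO)-5-chloro-2-[(1R)-1-(methoxymethoxy)propyl]oxocane | C=CC[C@@H]1O[C@@H]([C@H](OCOC)CC)C[C@H](O[Si](c2ccccc2)(c2ccccc2)C(C)(C)C)[C@@H](Cl)C[C@H]1O[Si](C)(C)C(C)(C)C | intermediate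
24 | (2R,4S,5S,7R,8S)-8-allyl-4-(TBDPSO)-5-chloro-2-[(1R)-1-(methoxymethoxy)propyl]oxocan-7-ol | C=CC[C@@H]1O[C@@H]([C@H](OCOC)CC)C[C@H](O[Si](c2ccccc2)(c2ccccc2)C(C)(C)C)[C@@H](Cl)C[C@H]1O | intermediate
25 | (2R,4S,5S,7S,8S)-8-allyl-4-(TBDPSO)-5,7-dichloro-2-[(1R)-1-(methoxymethoxy)propyl]oxocane | C=CC[C@@H]1O[C@@H]([C@H](OCOC)CC)C[C@H](O[Si](c2ccccc2)(c2ccccc2)C(C)(C)C)[C@@H](Cl)C[C@@H]1Cl | intermediate
26 | (2R,4S,5S,7S,8S)-8-allyl-5,7-dichloro-2-[(1R)-1-(methoxymethoxy)propyl]oxocan-4-ol | C=CC[C@@H]1O[C@@H]([C@H](OCOC)CC)C[C@H](O)[C@@H](Cl)C[C@@H]1Cl | intermediate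
27 | (2R,4S,5S,7S,8S)-8-allyl-5,7-dichloro-2-[(1R)-1-(methoxymethoxy)propyl]oxocan-4-yl acetate | C=CC[C@@H]1O[C@@H]([C@H](OCOC)CC)C[C@H](OC(C)=O)[C@@H](Cl)C[C@@H]1Cl | intermediate
28 | (2R,4S,5S,7S,8S)-5,7-dichloro-2-[(1R)-1-(methoxymethoxy)propyl]-8-[(2E)-4-oxobut-2-en-1-yl]oxocan-4-yl acetate | O=C/C=C/C[C@@H]1O[C@@H]([C@H](OCOC)CC)C[C@H](OC(C)=O)[C@@H](Cl)C[C@@H]1Cl | intermediate
29 | (2R,4S,5S,7S,8S)-5,7-dichloro-2-[(1R)-1-(methoxymethoxy)propyl]-8-[(2E)-pent-2-en-4-yn-1-yl]oxocan-4-yl acetate | C#C/C=C/C[C@@H]1O[C@@H]([C@H](OCOC)CC)C[C@H](OC(C)=O)[C@@H](Cl)C[C@@H]1Cl | intermediate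
30 | (2R,4S,5S,7S,8S)-5,7-dichloro-2-[(1R)-1-hydroxypropyl]-8-[(2E)-pent-2-en-4-yn-1-yl]oxocan-4-yl acetate | C#C/C=C/C[C@@H]1O[C@@H]([C@H](O)CC)C[C@H](OC(C)=O)[C@@H](Cl)C[C@@H]1Cl | intermediate
31 | (2R,4S,5S,7S,8S)-2-[(1S)-1-bromopropyl]-5,7-dichloro-8-[(2E)-pent-2-en-4-yn-1-yl]oxocan-4-yl acetate | C#C/C=C/C[C@@H]1O[C@@H]([C@@H](Br)CC)C[C@H](OC(C)=O)[C@@H](Cl)C[C@@H]1Cl | target

## Step count and risks

Total step count: 26. Longest linear sequence: 25 steps (1 → 31 through steps 1–7 and 9–26); step 8 is a one-step branch.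

The three steps most likely to fail:

Step 16 (eight-membered lactonisation; oligomers or attack of the carboxylate on C9–Cl may compete). The fallback closes the ring at the acetal oxidation level instead of by acylation; it sets out from 18 and comes back at 23. Borane–dimethyl sulfide (THF, 0 °C → rt) reduces the acid to (2R,4S,5S,7R,8R)-2-(TBSO)-5-(TBDPSO)-4-chloro-8-(methoxymethoxy)decane-1,7-diol F1. TEMPO/PhI(OAc)2 then oxidises only the primary alcohol to (2R,4S,5S,7R,8R)-2-(TBSO)-5-(TBDPSO)-4-chloro-7-hydroxy-8-(methoxymethoxy)decanal F2. Treating F2 with CH2=CHCH2SiMe3 and Me3SiOTf (CH2Cl2, −78 °C) lets the C12 hydroxyl add to the activated aldehyde, so the oxocane closes as oxocarbenium ion 22 and is allylated in the same flask to 23 (the allyl counterpart of the hydroxy-ketone/silane reductive cyclisations used for simple 2,8-disubstituted oxocanes).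

Step 18 (facial selectivity of the C-allylation is argued by analogy, not proven on this ring). The fallback is stereocomplementary: it sets out from 19 and comes back at 23. One equivalent of CH2=CHCH2MgBr (THF, −78 °C) opens the lactone to (5R,7S,8S,10R,11R)-5-(TBSO)-8-(TBDPSO)-7-chloro-10-hydroxy-11-(methoxymethoxy)tridec-1-en-4-one F3. Et3SiH/Me3SiOTf (CH2Cl2, −78 °C) then effects reductive cyclisation, in which hydride takes the trajectory that the allyl group takes in step 18. It therefore gives 23 in the case that step 18 delivers mainly the C6 epimer.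

Step 26 (late bromination next to the ring oxygen in the presence of the enyne; elimination or participation can lower the yield). The fallback changes the order so that halogenation is finished before the enyne exists; it sets out from 27 and comes back at 31. ZnBr2/n-PrSH gives (2R,4S,5S,7S,8S)-8-allyl-5,7-dichloro-2-[(1R)-1-hydroxypropyl]oxocan-4-yl acetate F4. CBr4/(n-C8H17)3P (toluene, 70 °C) gives (2R,4S,5S,7S,8S)-8-allyl-2-[(1S)-1-bromopropyl]-5,7-dichlorooxocan-4-yl acetate F5. Cross-metathesis with (E)-crotonaldehyde and the second-generation Grubbs catalyst gives (2R,4S,5S,7S,8S)-2-[(1S)-1-bromopropyl]-5,7-dichloro-8-[(2E)-4-oxobut-2-en-1-yl]oxocan-4-yl acetate F6. Colvin homologation (Me3SiCHN2, n-BuLi, THF, −78 °C) then gives 31.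

Further compounds

F1 | step 16 | (2R,4S,5S,7R,8R)-2-(TBSO)-5-(TBDPSO)-4-chloro-8-(methoxymethoxy)decane-1,7-diol | OC[C@H](O[Si](C)(C)C(C)(C)C)C[C@H](Cl)[C@@H](O[Si](c1ccccc1)(c1ccccc1)C(C)(C)C)C[C@@H](O)[C@H](OCOC)CC
F2 | step 16 | (2R,4S,5S,7R,8R)-2-(TBSO)-5-(TBDPSO)-4-chloro-7-hydroxy-8-(methoxymethoxy)decanal | O=C[C@H](O[Si](C)(C)C(C)(C)C)C[C@H](Cl)[C@@H](O[Si](c1ccccc1)(c1ccccc1)C(C)(C)C)C[C@@H](O)[C@H](OCOC)CC
F3 | step 18 | (5R,7S,8S,10R,11R)-5-(TBSO)-8-(TBDPSO)-7-chloro-10-hydroxy-11-(methoxymethoxy)tridec-1-en-4-one | C=CCC(=O)[C@H](O[Si](C)(C)C(C)(C)C)C[C@H](Cl)[C@@H](O[Si](c1ccccc1)(c1ccccc1)C(C)(C)C)C[C@@H](O)[C@H](OCOC)CC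
F4 | step 26 | (2R,4S,5S,7S,8S)-8-allyl-5,7-dichloro-2-[(1R)-1-hydroxypropyl]oxocan-4-yl acetate | C=CC[C@@H]1O[C@@H]([C@H](O)CC)C[C@H](OC(C)=O)[C@@H](Cl)C[C@@H]1Cl
F5 | step 26 | (2R,4S,5S,7S,8S)-8-allyl-2-[(1S)-1-bromopropyl]-5,7-dichlorooxocan-4-yl acetate | C=CC[C@@H]1O[C@@H]([C@@H](Br)CC)C[C@H](OC(C)=O)[C@@H](Cl)C[C@@H]1Cl
F6 | step 26 | (2R,4S,5S,7S,8S)-2-[(1S)-1-bromopropyl]-5,7-dichloro-8-[(2E)-4-oxobut-2-en-1-yl]oxocan-4-yl acetate | O=C/C=C/C[C@@H]1O[C@@H]([C@@H](Br)CC)C[C@H](OC(C)=O)[C@@H](Cl)C[C@@H]1Cl
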